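## Analysis of the target

The target is a bicyclic sesquiterpenoid ester of the eremophilane type. Numbering used throughout: ring A is C1–C5 plus C10, ring B is C5–C10, C14 is the methyl on C5, C15 the methyl on C4, and C11–C13 the hydroxyisopropyl group on C7. Ring B is a cross-conjugated cyclohexa-2,5-dienone (C6=C7–C8(=O)–C9=C10) whose only sp3 atom is the quaternary C5. Ring A carries three contiguous stereocentres, C3 (acyloxy), C4 (methyl) and C5 (methyl), all R. The two methyl groups are cis and the C3 oxygen is trans to both; because C14 is necessarily axial on ring A, C15 and the C3 oxygen are equatorial.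

The sensitive groups are:
- the (Z)-2-methyl-3-(methylsulfanyl)acrylate, a push–pull alkene with oxidisable sulfur, held in its less stable geometry;
- the tertiary C11 alcohol, which in any precursor with sp3 C7 is a β-hydroxy ketone open to dehydration and retro-aldol cleavage;
- the dienone, which rearranges under acid and, once its carbonyl is reduced, ionises to an arenium-type cation.

The difficulty is that C5 must be made as one enantiomer although it ends up between two sp2 carbons, and that C3 and C4 must then be set relative to it without touching the ester sulfur. The strategy rests on one feature: C5 bears a methyl group and lies 1,4 to the C8 carbonyl across ring B. That is the pattern left by a [4+2] addition of a 2-siloxydiene (C7–C10) to methacrolein (C4, C5, C6, C14), and C7–C9 together with C11–C13 are the carbon skeleton of diacetone alcohol.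

## Retrosynthetic reasoning

**Ester bond (28 to 20 and 26).** The C3–O acyl bond is cut first. The sulfur-bearing acyl group would not survive the oxidations, the hydroboration or the palladium chemistry that the core requires, and its Z geometry is fragile, so it enters last. The forward reaction must acylate the secondary C3 hydroxyl of 20 beside the tertiary C11 hydroxyl, which the steric difference allows. Acid 26 is traced to iodo acid 25 by cutting the C–S bond (vinylic substitution with retention), then to iodo alcohol 23 and to propargyl alcohol 21. The Z geometry comes from an anti-carbometalation in which a five-membered metal chelate forces the metal, and later iodine and sulfur, cis to the oxygenated carbon.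

**Hydration of C3=C4 (20 to 19, 18 and 16).** The C3–O and C4–H bonds are removed together as a syn hydroboration–oxidation of the C3=C4 alkene of dienone 16. This sets both centres in one stereospecific event and makes C5 the only source of facial bias: attack opposite the axial C14 gives C3–O trans and C15 cis to C14. The hydration is deliberately placed after ring B has become fully planar. With C10 still sp3, C14 is axial on ring A only in a trans-fused framework, so the face attacked would depend on the endo/exo outcome of the cycloaddition. At the stage of 16 that dependence is gone. The price is that the carbonyl is reduced in passing (18) and restored by a chemoselective allylic oxidation (19) before the tertiary silyl ether is removed (20).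

**Unsaturation of ring B (16 to 14 and 13).** The C9=C10 bond is traced to the silyl enol ether that the cycloaddition leaves at C8=C9 in 13 (Saegusa–Ito oxidation to 14). The C6=C7 bond is traced to a second enol ether, 15, formed from 14. This uses the enol ether productively instead of hydrolysing and re-protecting C8, and it erases C7 and C10, so both cycloaddition diastereomers converge.

**Ring A (13 to 12, then 11, 10 and 9).** The C3=C4 bond is cut by ring-closing metathesis, because its two alkene partners sit on C5 and C10, exactly the atoms the cycloaddition joins. The isopropenyl group of 12 is traced through methyl ketone 11 and carbinol 10 to the formyl group of 9: C15 arrives as a methyl nucleophile, and the methylene carbon is sacrificial and leaves in the metathesis.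

**Ring B, the key disconnection (9 to 7 and 8).** The C5–C10 and C6–C7 bonds are cut together. This removes the quaternary centre and the ring in one step and leads to two achiral fragments, diene 7 and methacrolein 8. The forward reaction has to control only one thing absolutely, the face of the enal, which a chiral Lewis acid bound to the formyl group can do.

**Diene (7 to 6, 4, 2, 3 and 1).** The siloxydiene is the enol ether of enone 6. Cutting its C9=C10 alkene as an aldol condensation gives silylated diacetone alcohol 2 and pent-4-enal 3, and 2 comes from diacetone alcohol 1. The forward reactions need kinetic enolisation of 2 at its methyl group and α′-enolisation of 6 with the enol ether geometry that lets the diene reach the s-cis conformation.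

## Alternatives that were turned down

**Alternative 1: angular methyl from a cyclopropane.** C14 is treated as the methylene of a cyclopropane spanning C4 and C5. In the forward key step a Simmons–Smith zinc carbenoid, held by the C3 hydroxyl of allylic alcohol A1, is delivered to the tetrasubstituted C4=C5 alkene on the hydroxyl face to give cyclopropyl carbinol A2. Oxidation at C3 and reductive opening of the C4–C14 bond would then release the angular methyl.
- For: hydroxyl-directed cyclopropanation is among the most dependable ways to place a carbon on a hindered alkene with complete facial control. On reliability of the key step it is stronger than the cycloaddition chosen here.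
- Against: the directing hydroxyl puts C14 cis to the C3 oxygen, whereas the target has them trans. C3 therefore has to be destroyed and rebuilt by a ketone reduction in which the axial C14 blocks the axial hydride path that would give the equatorial alcohol. C4 depends on an enolate protonation. A2 still lacks C11 and both ring-B double bonds and carries C8 as a ketal. The absolute configuration must be bought separately in making A1, including a C10 centre that is later planarised.
- Comparison: the chosen route accepts a less certain key step but brings C11 and the C8 oxygen in from the start and sets C3 and C4 once, in the correct sense.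

**Alternative 2: both rings from a chain by a metal-catalysed dienyne cycloaddition.** The C5–C10 and C8–C9 bonds are cut. In the forward key step a zerovalent nickel catalyst with a bulky triaryl phosphite adds the C9≡C10 alkyne of dienyne A3 across its C5=C6–C7=C8 diene to give bicyclic 1,4-diene A4. Oxidation of the doubly allylic C8 methylene, desilylation and acylation would follow.
- For: it is the most convergent plan. Both rings close at once, C3 and C4 are made in the open chain where their control does not depend on ring conformation, and the endgame from A4 is shorter than the one here. On these points it is stronger.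
- Against: the diene terminus C5 is fully substituted, with the methyl in the inside position, so the s-cis conformation is penalised. The four-atom tether closes a six-membered ring, the slower mode for this reaction. The configuration of the quaternary C5 rests on induction from C4 through the tether. A3 itself needs a stereodefined trisubstituted diene bearing a tertiary silyl ether and a syn C3/C4 pair, a long preparation.
- Comparison: the chosen route puts its risk into an intermolecular cycloaddition in which a catalyst controls a single centre, and it builds its diene in four steps.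

**Alternative 3: dearomatising para-alkylation of a phenol.** The C4–C5 bond is cut. In the forward key step a potassium alkoxide base converts phenol mesylate A5 into its phenoxide, whose para carbon C5 displaces the C4 mesylate with inversion to give silylated dienone A6.
- For: A6 already has the dienone, C11 and all three stereocentres. No dehydrogenation and no carbonyl manipulation are needed, and an all-equatorial chair transition state matches the target's relative configuration. After the key step only desilylation and acylation remain, so on step count after the key step it is clearly stronger.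
- Against: the displacement is at a secondary carbon next to a silyloxy-bearing carbon, by a tetrasubstituted arene carbon, under a strong base, so elimination is the expected competitor. The ortho-hydroxybenzylic tertiary alcohol of A5 is a quinone methide precursor. A5 needs two reagent-controlled stereocentres and the differentiation of two very similar secondary hydroxyls.
- Comparison: the chosen route needs one reagent-controlled centre, avoids a displacement at a hindered secondary carbon, and relays C3 and C4 from C5 by a syn addition whose facial course can be argued from the structure.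

Key step: step 5

## Assumptions

- Sense of induction: with the catalyst from (S)-α,α-diphenylprolinol the diene is taken to add to the methacrolein face that gives (S)-C5 in adduct 9, as the formyl C–H···O binding model for 2-substituted acroleins predicts. If the opposite sense were met, the enantiomeric catalyst would be used with no other change.
- Endo/exo: adduct 9 is drawn as the formyl-endo diastereomer (formyl, C7 and C10 substituents all cis), the usual outcome for an open-chain diene. Any formyl-exo adduct follows the same steps and merges with the main series at 16.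

## Route

Step 1
Reactants: 1 diacetone alcohol (4-hydroxy-4-methylpentan-2-one)
Product: 2 4-methyl-4-(triethylsilyloxy)pentan-2-one
Conditions: Et3SiOTf, 2,6-lutidine, CH2Cl2, −78 → 0 °C
Reagents that add atoms: triethylsilyl trifluoromethanesulfonate, CC[Si](CC)(CC)OS(=O)(=O)C(F)(F)F
Why: A silyl triflate with a hindered pyridine base silylates a tertiary alcohol at low temperature faster than it enolises the methyl ketone; the silyl ether blocks the retro-aldol cleavage that the free alkoxide would undergo in step 2.

Step 2
Reactants: 2 4-methyl-4-(triethylsilyloxy)pentan-2-one; 3 pent-4-enal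
Product: 4 6-hydroxy-2-methyl-2-(triethylsilyloxy)dec-9-en-4-one (racemic at the carbinol)
Conditions: LiN(iPr)2 (commercial solution), THF, −78 °C; then 3; aq. NH4Cl
Reagents that add atoms: none
Why: Kinetic deprotonation takes the methyl group and not the neopentyl-type methylene, and the lithium enolate adds to the aldehyde (directed aldol addition); the new carbinol centre is lost in step 3, so it needs no control.

Step 3
Reactants: 4 6-hydroxy-2-methyl-2-(triethylsilyloxy)dec-9-en-4-one
Product: 6 (5E)-2-methyl-2-(triethylsilyloxy)deca-5,9-dien-4-one, via mesylate 5 (not isolated)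
Conditions: CH3SO2Cl, Et3N, CH2Cl2, 0 °C; then DBU, 0 → 25 °C
Reagents that add atoms: none
Why: Mesylation followed by E1cB elimination through the enolate on the carbinol side gives the conjugated E-enone; the mesylate leaves far more readily than the tertiary silanolate on the other side of the carbonyl.

Step 4
Reactants: 6 (5E)-2-methyl-2-(triethylsilyloxy)deca-5,9-dien-4-one
Product: 7 (3Z,5E)-4-(tert-butyldimethylsilyloxy)-2-methyl-2-(triethylsilyloxy)deca-3,5,9-triene
Conditions: tBuMe2SiOTf, Et3N, CH2Cl2, −78 → 0 °C; filtration through basic alumina
Reagents that add atoms: tert-butyldimethylsilyl trifluoromethanesulfonate, CC(C)(C)[Si](C)(C)OS(=O)(=O)C(F)(F)F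
Why: Soft enolisation of an enone with a silyl triflate and a tertiary amine removes an α′-hydrogen and gives the cross-conjugated 2-siloxydiene; the enol ether should form with the bulky C11 group trans to the vinyl group (Z), the geometry free of allylic strain and the only one that can reach the s-cis conformation.

Step 5
Reactants: 7 (3Z,5E)-4-(tert-butyldimethylsilyloxy)-2-methyl-2-(triethylsilyloxy)deca-3,5,9-triene; 8 methacrolein
Product: 9 (1S,2R,5S)-2-(but-3-en-1-yl)-4-(tert-butyldimethylsilyloxy)-1-methyl-5-[2-(triethylsilyloxy)propan-2-yl]cyclohex-3-ene-1-carbaldehyde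
Conditions: (S)-oxazaborolidine C24H24BNO (20 mol %), HN(SO2CF3)2 (18 mol %), 8 (3 equiv), CH2Cl2, −78 → −40 °C; Et3N quench
Reagents that add atoms: none
Why: The boron of the protonated oxazaborolidine binds the formyl oxygen of s-trans methacrolein syn to the formyl hydrogen, which in turn contacts the ring oxygen, so the enal is held over one phenyl group and only one of its faces is open. The closest known reaction type is the oxazaborolidinium-catalysed Diels–Alder reaction of 2-substituted acroleins with acyclic dienes, 2-siloxydienes included, which gives α-quaternary aldehydes. Ring B is closed by a concerted, asynchronous, suprafacial [4+2] cycloaddition in which the enol ether carbon C7 bonds to the β-carbon C6 ahead of the C10–C5 bond. C5 is set by the catalyst through the choice of the enal face; C7 and C10 come out cis to one another because both diene substituents are outside groups, and their relation to C5 (formyl-endo expected) is not needed later. The step needs regioselectivity, which the siloxy group secures by placing the largest HOMO coefficient on C7 so that C8 ends up 1,4 to C5, reinforced by the alkyl group on C10. It also needs chemoselectivity for the diene over the unactivated terminal alkene and a rate at low temperature that outruns silyl transfer to the triflimide; the unhindered CH2 terminus of the dienophile meeting the hindered diene terminus is the favourable pairing.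

Step 6
Reactants: 9 the cycloadduct aldehyde
Product: 10 1-[(1S,2R,5S)-2-(but-3-en-1-yl)-4-(tert-butyldimethylsilyloxy)-1-methyl-5-[2-(triethylsilyloxy)propan-2-yl]cyclohex-3-en-1-yl]ethan-1-ol (carbinol epimers)
Conditions: CH3MgBr, THF, −78 → 0 °C; aq. NH4Cl
Reagents that add atoms: methylmagnesium bromide, C[Mg]Br
Why: Grignard addition to an aldehyde without α-hydrogen; the silyl enol ether and the silyl ether are inert to the reagent, and the carbinol epimers are both oxidised in step 7.

Step 7
Reactants: 10 the secondary carbinol
Product: 11 1-[(1S,2R,5S)-2-(but-3-en-1-yl)-4-(tert-butyldimethylsilyloxy)-1-methyl-5-[2-(triethylsilyloxy)propan-2-yl]cyclohex-3-en-1-yl]ethan-1-one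
Conditions: Dess–Martin periodinane, NaHCO3, CH2Cl2, 0 → 25 °C
Reagents that add atoms: none
Why: Dess–Martin oxidation under bicarbonate buffering gives the methyl ketone without the acid that would hydrolyse the enol ether.

Step 8
Reactants: 11 the methyl ketone
Product: 12 (1S,2R,5S)-2-(but-3-en-1-yl)-4-(tert-butyldimethylsilyloxy)-1-methyl-1-(prop-1-en-2-yl)-5-[2-(triethylsilyloxy)propan-2-yl]cyclohex-3-ene
Conditions: Ph3PCH3Br, KOtBu, toluene, 25 → 80 °C
Reagents that add atoms: methyltriphenylphosphonium bromide, C[P+](c1ccccc1)(c1ccccc1)c1ccccc1.[Br-]
Why: Wittig methylenation with an excess of the non-stabilised ylide at raised temperature is the usual answer to a methyl ketone on a quaternary carbon; no stereocentre is touched.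

Step 9
Reactants: 12 the isopropenyl butenyl cyclohexene
Product: 13 (4aR,7S,8aS)-6-(tert-butyldimethylsilyloxy)-1,8a-dimethyl-7-[2-(triethylsilyloxy)propan-2-yl]-3,4,4a,7,8,8a-hexahydronaphthalene
Conditions: second-generation Grubbs catalyst C46H65Cl2N2PRu (5 mol %), CH2Cl2, 40 °C
Reagents that add atoms: none
Why: Ring-closing metathesis between the monosubstituted and the 1,1-disubstituted alkene closes ring A as a trisubstituted cyclohexene and releases ethene; the ring enol ether is too hindered to engage the ruthenium carbene, and the two chains sit on adjacent ring atoms, so a six-membered ring closes in either diastereomeric series.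

Step 10
Reactants: 13 the bicyclic silyl enol ether
Product: 14 (3S,4aR)-4a,5-dimethyl-3-[2-(triethylsilyloxy)propan-2-yl]-4,4a,7,8-tetrahydronaphthalen-2(3H)-one
Conditions: Pd(OAc)2 (1.1 equiv), MeCN, 25 → 40 °C
Reagents that add atoms: none
Why: Saegusa–Ito oxidation: divalent palladium adds to the enol ether carbon C9, the silyl group leaves as its acetate, and β-hydride elimination of H10 gives the C9=C10 enone. C10 becomes planar, so any exo-derived material now differs only at the epimerisable C7.

Step 11
Reactants: 14 the enone
Product: 16 (4aR)-4a,5-dimethyl-3-[2-(triethylsilyloxy)propan-2-yl]-7,8-dihydronaphthalen-2(4aH)-one, via trimethylsilyl dienol ether 15 (not isolated)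
Conditions: LiN(iPr)2, THF, −78 °C; Me3SiCl, Et3N; then Pd(OAc)2 (1.2 equiv), MeCN, 25 °C
Reagents that add atoms: none
Why: Kinetic deprotonation of an enone occurs at the α′ position (the axial C7–H, with the bulky group equatorial), and silylation gives the 2-siloxydiene 15. A second Saegusa–Ito oxidation can eliminate only toward C6 because C11 has no hydrogen; C7 becomes planar and both diastereomeric series converge on one compound.

Step 12
Reactants: 16 the cross-conjugated dienone
Product: 18 (4aR,5R,6R)-4a,5-dimethyl-3-[2-(triethylsilyloxy)propan-2-yl]-2,4a,5,6,7,8-hexahydronaphthalene-2,6-diol (C8 carbinol epimers), via organoborane 17 (not isolated)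
Conditions: BH3·THF (1.5 equiv), THF, −10 → 0 °C; then NaOH, H2O2, 0 → 25 °C
Reagents that add atoms: hydrogen peroxide, OO
Why: Hydroboration–oxidation with concurrent carbonyl reduction: the C3=C4 alkene, whose boron-accepting carbon C3 is flanked only by a methylene, should react ahead of the two ring-B alkenes, which are conjugated to the carbonyl until it is reduced and afterwards carry an allylic oxygen and hindered termini. Boron adds to C3 and hydrogen to C4 in a syn four-centre addition on the face opposite the axial C14 methyl, the only group that differentiates the faces once ring B is planar; oxidation with retention gives the (3R,4R) arrangement of the target, and the C8 carbinol is removed in step 13.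

Step 13
Reactants: 18 the diol
Product: 19 (4aR,5R,6R)-6-hydroxy-4a,5-dimethyl-3-[2-(triethylsilyloxy)propan-2-yl]-5,6,7,8-tetrahydronaphthalen-2(4aH)-one
Conditions: MnO2 (excess), CH2Cl2, 25 °C
Reagents that add atoms: none
Why: MnO2 oxidises the doubly allylic C8 alcohol back to the dienone and leaves the saturated secondary C3 alcohol alone (chemoselective allylic oxidation under neutral conditions, which the acid-labile dienol requires).

Step 14
Reactants: 19 the hydroxy dienone silyl ether
Product: 20 (4aR,5R,6R)-6-hydroxy-3-(2-hydroxypropan-2-yl)-4a,5-dimethyl-5,6,7,8-tetrahydronaphthalen-2(4aH)-one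
Conditions: HF·pyridine, pyridine, THF, 0 → 25 °C
Reagents that add atoms: none
Why: Fluoride-mediated desilylation; with C7 now sp2 the freed tertiary alcohol can no longer dehydrate into conjugation, and the buffered reagent avoids the strong acid that a dienone rearrangement would need.

Step 15
Reactants: 21 propargyl alcohol
Product: 23 (2Z)-3-iodo-2-methylprop-2-en-1-ol, via cyclic vinylmagnesium alkoxide 22 (not isolated)
Conditions: CH3MgBr (2.5 equiv), CuI (10 mol %), Et2O, −10 → 25 °C; then I2, −10 °C; aq. NH4Cl
Reagents that add atoms: methylmagnesium bromide, C[Mg]Br; iodine, II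
Why: Copper-catalysed anti-carbomagnesiation of the propargylic alkoxide places methyl on the internal carbon and magnesium on the terminal carbon inside a five-membered chelate, so iodinolysis with retention gives the Z iodide (iodine cis to CH2OH).

Step 16
Reactants: 23 (2Z)-3-iodo-2-methylprop-2-en-1-ol
Product: 25 (2Z)-3-iodo-2-methylprop-2-enoic acid, via iodo enal 24 (not isolated)
Conditions: MnO2, CH2Cl2, 25 °C, dark, filter; then NaClO2, NaH2PO4, 2-methylbut-2-ene, tBuOH/H2O, 0 °C
Reagents that add atoms: sodium chlorite, [Na+].[O-]Cl=O
Why: MnO2 oxidises the allylic alcohol to the enal, which is not stored but oxidised at once by chlorite (Pinnick oxidation); neither reagent touches the vinyl iodide, and the alkene scavenger removes the hypochlorite.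

Step 17
Reactants: 25 (2Z)-3-iodo-2-methylprop-2-enoic acid
Product: 26 (2Z)-2-methyl-3-(methylsulfanyl)prop-2-enoic acid
Conditions: NaSCH3 (2.2 equiv), CuI (10 mol %), DMF, 0 → 25 °C; then 1 M HCl, 0 °C
Reagents that add atoms: sodium methanethiolate, [Na+].[S-]C
Why: Vinylic substitution of a β-iodoacrylate by thiolate, whether by addition–elimination or through monovalent copper, proceeds with retention, so sulfur takes the position cis to the carboxyl group.

Step 18
Reactants: 26 (2Z)-2-methyl-3-(methylsulfanyl)prop-2-enoic acid; 20 the dihydroxy dienone
Product: 28 (1R,2R,8aR)-7-(2-hydroxypropan-2-yl)-1,8a-dimethyl-6-oxo-1,2,3,4,6,8a-hexahydronaphthalen-2-yl (2Z)-2-methyl-3-(methylsulfanyl)prop-2-enoate, via mixed anhydride 27 (not isolated)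
Conditions: 2,4,6-Cl3C6H2COCl, Et3N, toluene, 25 °C; then 20, DMAP, 0 → 25 °C
Reagents that add atoms: none
Why: Yamaguchi esterification: the mixed anhydride acylates the secondary equatorial C3 hydroxyl under DMAP catalysis, while the tertiary C11 hydroxyl should not react at room temperature; introduced last, the sulfur ester meets no oxidant, borane or palladium.

## Compound list

1 | diacetone alcohol (4-hydroxy-4-methylpentan-2-one) | CC(=O)CC(C)(C)O | starting material
2 | 4-methyl-4-(triethylsilyloxy)pentan-2-one | CC(=O)CC(C)(C)O[Si](CC)(CC)CC | intermediate
3 | pent-4-enal | C=CCCC=O | starting material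
4 | 6-hydroxy-2-methyl-2-(triethylsilyloxy)dec-9-en-4-one (racemic carbinol) | C=CCCC(O)CC(=O)CC(C)(C)O[Si](CC)(CC)CC | intermediate
5 | methanesulfonate of 4 | C=CCCC(OS(C)(=O)=O)CC(=O)CC(C)(C)O[Si](CC)(CC)CC | intermediate (not isolated)
6 | (5E)-2-methyl-2-(triethylsilyloxy)deca-5,9-dien-4-one | C=CCC/C=C/C(=O)CC(C)(C)O[Si](CC)(CC)CC | intermediate
7 | (3Z,5E)-4-(tert-butyldimethylsilyloxy)-2-methyl-2-(triethylsilyloxy)deca-3,5,9-triene | C=CCC/C=C/C(O[Si](C)(C)C(C)(C)C)=C/C(C)(C)O[Si](CC)(CC)CC | intermediate
8 | methacrolein | CC(=C)C=O | starting material
9 | (1S,2R,5S)-2-(but-3-en-1-yl)-4-(tert-butyldimethylsilyloxy)-1-methyl-5-[2-(triethylsilyloxy)propan-2-yl]cyclohex-3-ene-1-carbaldehyde | O=C[C@@]1(C)C[C@@H](C(C)(C)O[Si](CC)(CC)CC)C(O[Si](C)(C)C(C)(C)C)=C[C@H]1CCC=C | intermediate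
10 | 1-[(1S,2R,5S)-2-(but-3-en-1-yl)-4-(tert-butyldimethylsilyloxy)-1-methyl-5-[2-(triethylsilyloxy)propan-2-yl]cyclohex-3-en-1-yl]ethan-1-ol (carbinol epimers) | CC(O)[C@@]1(C)C[C@@H](C(C)(C)O[Si](CC)(CC)CC)C(O[Si](C)(C)C(C)(C)C)=C[C@H]1CCC=C | intermediate
11 | 1-[(1S,2R,5S)-2-(but-3-en-1-yl)-4-(tert-butyldimethylsilyloxy)-1-methyl-5-[2-(triethylsilyloxy)propan-2-yl]cyclohex-3-en-1-yl]ethan-1-one | CC(=O)[C@@]1(C)C[C@@H](C(C)(C)O[Si](CC)(CC)CC)C(O[Si](C)(C)C(C)(C)C)=C[C@H]1CCC=C | intermediate
12 | (1S,2R,5S)-2-(but-3-en-1-yl)-4-(tert-butyldimethylsilyloxy)-1-methyl-1-(prop-1-en-2-yl)-5-[2-(triethylsilyloxy)propan-2-yl]cyclohex-3-ene | C=C(C)[C@@]1(C)C[C@@H](C(C)(C)O[Si](CC)(CC)CC)C(O[Si](C)(C)C(C)(C)C)=C[C@H]1CCC=C | intermediate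
13 | (4aR,7S,8aS)-6-(tert-butyldimethylsilyloxy)-1,8a-dimethyl-7-[2-(triethylsilyloxy)propan-2-yl]-3,4,4a,7,8,8a-hexahydronaphthalene | CC1=CCC[C@@H]2C=C(O[Si](C)(C)C(C)(C)C)[C@H](C(C)(C)O[Si](CC)(CC)CC)C[C@]12C | intermediate
14 | (3S,4aR)-4a,5-dimethyl-3-[2-(triethylsilyloxy)propan-2-yl]-4,4a,7,8-tetrahydronaphthalen-2(3H)-one | CC1=CCCC2=CC(=O)[C@H](C(C)(C)O[Si](CC)(CC)CC)C[C@]12C | intermediate
15 | (4aR)-4a,5-dimethyl-3-[2-(triethylsilyloxy)propan-2-yl]-2-(trimethylsilyloxy)-4,4a,7,8-tetrahydronaphthalene | CC1=CCCC2=CC(O[Si](C)(C)C)=C(C(C)(C)O[Si](CC)(CC)CC)C[C@]12C | intermediate (not isolated)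
16 | (4aR)-4a,5-dimethyl-3-[2-(triethylsilyloxy)propan-2-yl]-7,8-dihydronaphthalen-2(4aH)-one | CC1=CCCC2=CC(=O)C(C(C)(C)O[Si](CC)(CC)CC)=C[C@]12C | intermediate
17 | C3 alkylborane and C8 alkoxyborane derived from 16 (representative form) | B[C@@H]1CCC2=CC(OB)C(C(C)(C)O[Si](CC)(CC)CC)=C[C@]2(C)[C@H]1C | intermediate (not isolated)
18 | (4aR,5R,6R)-4a,5-dimethyl-3-[2-(triethylsilyloxy)propan-2-yl]-2,4a,5,6,7,8-hexahydronaphthalene-2,6-diol (C8 carbinol epimers) | O[C@@H]1CCC2=CC(O)C(C(C)(C)O[Si](CC)(CC)CC)=C[C@]2(C)[C@H]1C | intermediate
19 | (4aR,5R,6R)-6-hydroxy-4a,5-dimethyl-3-[2-(triethylsilyloxy)propan-2-yl]-5,6,7,8-tetrahydronaphthalen-2(4aH)-one | O[C@@H]1CCC2=CC(=O)C(C(C)(C)O[Si](CC)(CC)CC)=C[C@]2(C)[C@H]1C | intermediate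
20 | (4aR,5R,6R)-6-hydroxy-3-(2-hydroxypropan-2-yl)-4a,5-dimethyl-5,6,7,8-tetrahydronaphthalen-2(4aH)-one | O[C@@H]1CCC2=CC(=O)C(C(C)(C)O)=C[C@]2(C)[C@H]1C | intermediate
21 | propargyl alcohol | C#CCO | starting material
22 | 4-methyl-2,5-dihydro-1,2-oxamagnesole (cyclic vinylmagnesium alkoxide) | CC1=C[Mg]OC1 | intermediate (not isolated)
23 | (2Z)-3-iodo-2-methylprop-2-en-1-ol | C/C(CO)=C/I | intermediate
24 | (2Z)-3-iodo-2-methylprop-2-enal | C/C(C=O)=C/I | intermediate (not isolated)
25 | (2Z)-3-iodo-2-methylprop-2-enoic acid | C/C(C(=O)O)=C/I | intermediate
26 | (2Z)-2-methyl-3-(methylsulfanyl)prop-2-enoic acid | CS/C=C(/C)C(=O)O | intermediate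
27 | (2Z)-2-methyl-3-(methylsulfanyl)prop-2-enoic 2,4,6-trichlorobenzoic anhydride | CS/C=C(/C)C(=O)OC(=O)c1c(Cl)cc(Cl)cc1Cl | intermediate (not isolated)
28 | (1R,2R,8aR)-7-(2-hydroxypropan-2-yl)-1,8a-dimethyl-6-oxo-1,2,3,4,6,8a-hexahydronaphthalen-2-yl (2Z)-2-methyl-3-(methylsulfanyl)prop-2-enoate | CS/C=C(/C)C(=O)O[C@@H]1CCC2=CC(=O)C(C(C)(C)O)=C[C@]2(C)[C@H]1C | target

## Step count and least certain steps

Total: 18 steps. Longest linear sequence: 15 steps (steps 1–14 and 18, from diacetone alcohol); the acid 26 is made in a three-step branch (steps 15–17).

**Step 5 (key step).** The diene terminus C7 carries a tert-alkyl group, so the cycloaddition may be slow. Silyl transfer from the enol ether to the triflimide would then produce an achiral silyl Lewis acid that erodes enantiomeric purity, and Mukaiyama-type addition at the formyl carbon or protodesilylation of the diene could take over. The fallback unloads that terminus and brings C11 in later. It sets out from 3 and 8 and returns at 14.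
- Pent-4-enal 3 and 1-(triphenylphosphoranylidene)propan-2-one give (E)-nona-3,8-dien-2-one F1.
- Soft enolisation (tBuMe2SiOTf, Et3N) gives 2-(tert-butyldimethylsilyloxy)nona-1,3,8-triene F2.
- The same catalysed cycloaddition with 8 gives the C7-unsubstituted adduct aldehyde F3.
- The operations of steps 6–10 (CH3MgBr; Dess–Martin periodinane; Wittig methylenation; ring-closing metathesis; Pd(OAc)2) lead through carbinol F4, methyl ketone F5, isopropenyl triene F6 and bicyclic silyl enol ether F7 to enone F8.
- Kinetic α′-deprotonation of F8 (LiN(iPr)2, −78 °C) and aldol addition to acetone give hydroxy ketone F9; silylation (Et3SiOTf, 2,6-lutidine) gives 14 as C7 epimers that converge at 16.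

**Step 12.** Once the carbonyl has been reduced, hydroboration of C9=C10 could compete with that of C3=C4 and be followed by β-elimination of the boron alkoxide. The cross-conjugated dienol could also ionise on any acidic handling. The fallback avoids borane and carbonyl reduction altogether. It sets out from 16 and returns at 19.
- m-Chloroperbenzoic acid (NaHCO3, CH2Cl2, 0 °C) should epoxidise only the isolated, electron-rich C3=C4 alkene, on the face opposite C14, giving epoxide F10.
- Me3SiOTf with DBU opens it at the tertiary C4, and loss of a C15 proton (C5 has none) gives allylic silyl ether F11.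
- K2CO3/MeOH frees allylic alcohol F12, which has an exocyclic C4 methylene.
- H2 with RhCl(PPh3)3 reduces only this 1,1-disubstituted alkene, from the face opposite C14, to give 19.

**Step 11.** Deprotonation of the hindered C7–H may be slow, so γ-deprotonation at C1 or loss of silanolate from C11 could compete, and palladation of a fully substituted enol ether carbon may be sluggish. The fallback sets out from 14 and returns at 16: the lithium enolate is captured at −78 °C by PhSeBr to give the C7 phenylselanyl ketone F13, and oxidation (H2O2, pyridine, CH2Cl2, 0 °C) triggers syn elimination of the selenoxide toward C6, the only β-hydrogen available, to give 16.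

**Step 8.** The basic ylide may enolise the methyl ketone faster than it adds to a carbonyl flanked by a quaternary carbon, leaving conversion incomplete. The fallback is a Peterson olefination. It sets out from 11 and returns at 12: Me3SiCH2Li with CeCl3 (THF, −78 °C) adds without enolisation to give β-hydroxysilane F14, and KH (THF, 0 → 25 °C) eliminates silanolate to give 12; base and not acid is used because of the enol ether.

**Step 18.** The activated push–pull acyl donor may lose its Z geometry through reversible conjugate addition of DMAP or carboxylate, and acylation of the hindered C3 hydroxyl may be slow enough to let this happen. The fallback forms the C–S bond last. It sets out from 20 and 25 and returns at 28: acid 25 is converted ((COCl)2, cat. DMF) into (2Z)-3-iodo-2-methylprop-2-enoyl chloride F15, which acylates 20 with 2,6-lutidine as the only base to give iodoacrylate ester F16. NaSCH3 (1.05 equiv, THF, −20 °C) then replaces iodine with retention to give 28.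

## Further compounds

F1 | step 5 | (E)-nona-3,8-dien-2-one | C=CCC/C=C/C(C)=O
F2 | step 5 | (3E)-2-(tert-butyldimethylsilyloxy)nona-1,3,8-triene | C=CCC/C=C/C(=C)O[Si](C)(C)C(C)(C)C
F3 | step 5 | (1S,2R)-2-(but-3-en-1-yl)-4-(tert-butyldimethylsilyloxy)-1-methylcyclohex-3-ene-1-carbaldehyde | O=C[C@@]1(C)CCC(O[Si](C)(C)C(C)(C)C)=C[C@H]1CCC=C
F4 | step 5 | 1-[(1S,2R)-2-(but-3-en-1-yl)-4-(tert-butyldimethylsilyloxy)-1-methylcyclohex-3-en-1-yl]ethan-1-ol (carbinol epimers) | CC(O)[C@@]1(C)CCC(O[Si](C)(C)C(C)(C)C)=C[C@H]1CCC=C
F5 | step 5 | 1-[(1S,2R)-2-(but-3-en-1-yl)-4-(tert-butyldimethylsilyloxy)-1-methylcyclohex-3-en-1-yl]ethan-1-one | CC(=O)[C@@]1(C)CCC(O[Si](C)(C)C(C)(C)C)=C[C@H]1CCC=C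
F6 | step 5 | (1S,2R)-2-(but-3-en-1-yl)-4-(tert-butyldimethylsilyloxy)-1-methyl-1-(prop-1-en-2-yl)cyclohex-3-ene | C=C(C)[C@@]1(C)CCC(O[Si](C)(C)C(C)(C)C)=C[C@H]1CCC=C
F7 | step 5 | (4aR,8aS)-6-(tert-butyldimethylsilyloxy)-1,8a-dimethyl-3,4,4a,7,8,8a-hexahydronaphthalene | CC1=CCC[C@@H]2C=C(O[Si](C)(C)C(C)(C)C)CC[C@]12C
F8 | step 5 | (4aR)-4a,5-dimethyl-4,4a,7,8-tetrahydronaphthalen-2(3H)-one | CC1=CCCC2=CC(=O)CC[C@]12C
F9 | step 5 | (4aR)-3-(2-hydroxypropan-2-yl)-4a,5-dimethyl-4,4a,7,8-tetrahydronaphthalen-2(3H)-one (C7 epimers) | CC1=CCCC2=CC(=O)C(C(C)(C)O)C[C@]12C
F10 | step 12 | 3,4-epoxide of 16 with the oxygen on the face opposite C14 | C[C@@]1(O2)[C@H]2CCC3=CC(=O)C(C(C)(C)O[Si](CC)(CC)CC)=C[C@]13C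
F11 | step 12 | trimethylsilyl ether of the C3 allylic alcohol with exocyclic C4 methylene | C=C1[C@H](O[Si](C)(C)C)CCC2=CC(=O)C(C(C)(C)O[Si](CC)(CC)CC)=C[C@]12C
F12 | step 12 | C3 allylic alcohol with exocyclic C4 methylene | C=C1[C@H](O)CCC2=CC(=O)C(C(C)(C)O[Si](CC)(CC)CC)=C[C@]12C
F13 | step 11 | C7 phenylselanyl derivative of 14 (C7 configuration not defined) | CC1=CCCC2=CC(=O)C([Se]c3ccccc3)(C(C)(C)O[Si](CC)(CC)CC)C[C@]12C
F14 | step 8 | β-hydroxysilane from 11 and (trimethylsilyl)methyllithium (carbinol epimers) | C[Si](C)(C)CC(C)(O)[C@@]1(C)C[C@@H](C(C)(C)O[Si](CC)(CC)CC)C(O[Si](C)(C)C(C)(C)C)=C[C@H]1CCC=C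
F15 | step 18 | (2Z)-3-iodo-2-methylprop-2-enoyl chloride | C/C(=C/I)C(Cl)=O
F16 | step 18 | (2Z)-3-iodo-2-methylprop-2-enoate of 20 at C3 | C/C(=C/I)C(=O)O[C@@H]1CCC2=CC(=O)C(C(C)(C)O)=C[C@]2(C)[C@H]1C
A1 | alternative 1 | allylic alcohol with C4=C5 alkene and C8 dioxolane | O[C@H]1CC[C@@H]2CC3(OCCO3)CCC2=C1C
A2 | alternative 1 | cyclopropyl carbinol with C14 on C4 and C5 | O[C@H]1CC[C@@H]2CC3(OCCO3)CC[C@@]24C[C@@]14C
A3 | alternative 2 | open-chain dienyne with C3 silyl ether and C4 methyl | C#CCC[C@@H](O[Si](C)(C)C(C)(C)C)[C@H](C)/C(C)=C/C(=C)C(C)(C)O[Si](CC)(CC)CC
A4 | alternative 2 | bicyclic 1,4-diene with C8 as a methylene | CC(C)(C)[Si](C)(C)O[C@@H]1CCC2=CCC(C(C)(C)O[Si](CC)(CC)CC)=C[C@]2(C)[C@H]1C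
A5 | alternative 3 | para-methylphenol with C3 silyl ether and C4 mesylate | Cc1cc(C(C)(C)O)c(O)cc1CC[C@@H](O[Si](C)(C)C(C)(C)C)[C@@H](C)OS(C)(=O)=O
A6 | alternative 3 | C3-silylated dienone core | CC(C)(C)[Si](C)(C)O[C@@H]1CCC2=CC(=O)C(C(C)(C)O)=C[C@]2(C)[C@H]1C
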